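## The problem

The target is an unsymmetrical diaryl ether with no stereocentre, so every difficulty is one of regiochemistry and chemoselectivity. Ring A is a methyl 2-hydroxy-4-methylbenzoate whose C6 oxygen is the bridge. Ring B is a benzyl alcohol in which the bridging carbon C1' lies between the hydroxymethyl-bearing C2' and the prenyloxy-bearing C6', with methoxy at C4'. The central C–O bond therefore joins a doubly ortho-substituted, electron-rich ring B carbon to a ring A carbon next to an ester, which is the least favourable case for an Ullmann or addition–elimination diaryl ether synthesis. Ring B carries three oxygen atoms that must end as three different ethers (aryl, methyl, prenyl), so any route from a polyphenolic ring B has to tell them apart. The aryl prenyl ether does not tolerate acid, hydrogenation, quinone oxidants or prolonged strong heating (Claisen rearrangement); the electron-rich benzylic alcohol is also acid-sensitive; and the ring A phenol must be masked while ketenes, acid chlorides and diazo reagents are in play. The protecting groups must therefore leave under non-acidic, non-reductive conditions. The feature that opens the key step is the sequence C6'(O)–C1'(O)–C2'(C)–C3'(H)–C4'(O)–C5'(H) around ring B: a 4-oxy-3-alkyl vinylketene supplies C6', C1', C2' and C3', an alkoxyacetylene supplies C5' and C4', and each oxygen comes from a different reagent.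

## Retrosynthesis

**Target 23 from 22.** The last operation cuts two O-protecting groups: the triisopropylsilyl (TIPS) ether of the benzylic alcohol and the 2-(trimethylsilyl)ethoxymethyl (SEM) ether of the ring A phenol in 22. Both are chosen because fluoride removes them. A methoxymethyl or benzyl group on ring A would require acid or hydrogen after the prenyl ether is in place. The forward step is one fluoride treatment in a basic medium.

**22 from 20 and 21.** The prenyl O–C bond is cut next, giving phenol 20 and prenyl bromide 21. The prenyl group cannot come earlier, because its oxygen is only created in the ring-forming step; coming late, it never meets light, ketenes or acid chlorides. Phenol 20 has one free hydroxyl, so the alkylation needs no selectivity.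

**20 from 12 and 15 (key disconnection).** Ring B is cut at C2'–C3', C3'–C4', C5'–C6' and C1'–C6', leading to diazo ketone 12 and methoxyacetylene 15. The neighbouring cut, the diaryl ether bond, would require coupling at a carbon flanked on both sides and a ring B with three oxygens already differentiated. Here the ring is built on the ether oxygen, which is already in place. The ketene oxygen becomes the free C6' hydroxyl and the alkyne oxygen the C4' methoxy. The forward reaction must generate the vinylketene and have it captured by 15 with methoxy meta to the new hydroxyl.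

**15 from 13.** Methoxyacetylene 15 is volatile and is made when needed from chloroacetaldehyde dimethyl acetal 13 by twofold elimination.

**12 from 9 and 10.** The bond between the carbonyl carbon (future C6') and the diazo carbon (future C3') is cut, giving acid 9 and diazomethane 10, joined through acid chloride 11. A diazo transfer onto a methyl ketone would need two more steps and is held in reserve. The forward step must make the acid chloride without free acid, because of the acetal-type SEM group.

**9 from 8.** Acid 9 comes from diester 8 by hydrolysis of one ester. The two esters differ sharply: the ring A ester sits between two ortho oxygen substituents and is shielded, while the acrylate ester is open.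

**8 from 2 and 7.** The vinyl C–O bond (ring A oxygen to future C1') is cut, giving phenol 2 and enol tosylate 7. This is where the plan gains most: the ring A oxygen is joined to an unhindered sp2 CH by addition–elimination and not to a congested aryl carbon. Only a base and a good leaving group on the β-carbon of an acrylate are needed.

**7 from 6, and 6 from 4 and 5.** Enol tosylate 7 is the O-sulfonyl derivative of formyl ester 6. Ester 6 arises by cutting the C–CHO bond, which leads to silyl ether 4 and methyl formate 5; 4 is the TIPS ether of methyl 3-hydroxypropanoate 3. The formate carbon becomes C1', C2 of 3 becomes C2' and C3 of 3 the hydroxymethyl carbon.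

**2 from 1.** Phenol 2 is the mono-SEM ether of the symmetric methyl 2,6-dihydroxy-4-methylbenzoate 1. Because 1 is symmetric, no regiochemical question arises.

## Roads not taken

**Alternative 1: aryne three-component coupling.** The cut is at the ring A C6–O bond and the C1–carboxyl bond. Ring A enters as the aryne released by fluoride from silylaryl triflate A2. The potassium salt of ring B phenol A3 adds at the aryne carbon remote from the acetal oxygen, and the neighbouring aryl anion is carboxylated and then O-methylated in the same flask to give A1.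
- Merits: two bonds and the whole skeleton in one operation; the regiochemistry of nucleophile addition to 3-alkoxyarynes is dependable; A1 is two deprotections from the target. In convergence and in step count after fragment union it is better than the chosen plan, which is linear over nine steps.
- Weak points: the aryl anion formed after phenoxide addition is normally protonated by the medium faster than a gaseous electrophile can intercept it. Carboxylative aryne couplings rest on neutral nitrogen nucleophiles that give zwitterions, not on a doubly ortho-substituted phenoxide. A3 already contains ring B with its three oxygens differentiated, so the central problem is assumed, not solved. A2 needs its own multistep synthesis. The methoxymethyl group of A1 must be removed with acid while the prenyl ether is present.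
- Comparison: the chosen plan has to set against the better convergence that it produces the ring B pattern in one step from acyclic pieces, joins the ring A oxygen to an unhindered carbon, and needs no acid after prenylation.

**Alternative 2: ring B as a cyclohexane-1,3-dione.** The cut is at C1'–C2' and C4'–C5' of a reduced ring B. Under alkoxide, aryloxyacetone A5 adds through its oxygen-bearing methylene to the β-carbon of silyloxycrotonate A6, and the methyl ketone enolate then condenses on the ester to give dione A4.
- Merits: cheap reagents, no photochemistry, no diazo compound, and ring A needs no protection. In reagent hazard and in ease of scale it is better than the chosen plan, which uses diazomethane 10 and a photochemical step.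
- Weak points: A5 has two enolisable positions, and A6 can deconjugate or lose its γ-silyloxy group under alkoxide. A4 is at the wrong oxidation level and must be dehydrogenated. The two ring oxygens of A4 (future C4' and C6') emerge as one enolised dione, so their separate methylation and prenylation is a new selectivity problem. Ring A must still be esterified next to free phenols.
- Comparison: the chosen plan delivers C4'–OMe and C6'–OH already differentiated and aromatic, with two steps left after ring formation, whereas this road adds oxidation, two selective alkylations and an esterification.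

**Alternative 3: ring A by cycloaddition.** The cut is at C1–C2 and C5–C6 of ring A. Diene A8 adds to aryloxypropiolate A9, and the adduct aromatises by loss of the acetal alkoxy group and desilylation to give A7.
- Merits: ring A appears with its hydrogen-bonded phenol and ester in place, without a protecting group; the orientation of such dienes towards propiolates is reliable; A7 is one fluoride step from the target. In its end game it is shorter and cleaner than the chosen plan.
- Weak points: the β-carbon of A9 carries a donor oxygen and a bulky, doubly ortho-substituted aryl group, which lowers dienophilicity and calls for temperatures at which the aryl prenyl ether and A8 are at risk. A9 must be made from phenol A3 by strong-base ynol ether chemistry, so ring B with all three oxygens differentiated is again presupposed.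
- Comparison: this road builds the easy ring and leaves the hard one to classical arene chemistry. The chosen plan accepts one protecting group on ring A in order to construct ring B itself.

Key step: step 9

Assumption: ethereal diazomethane 10 is taken as a stock reagent, freshly distilled from commercial N-methyl-N-nitroso-4-methylbenzenesulfonamide and KOH; the enol ether geometry drawn for 7 to 12 is the expected major isomer and the other isomer would serve equally.

## Route

**Step 1**
Reactants: 1 methyl 2,6-dihydroxy-4-methylbenzoate
Product: 2 methyl 2-hydroxy-4-methyl-6-{[2-(trimethylsilyl)ethoxy]methoxy}benzoate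
Conditions: SEMCl (1.05 equiv), iPr2NEt, CH2Cl2, 0 °C → rt
Reagents that add atoms: 2-(trimethylsilyl)ethoxymethyl chloride, C[Si](C)(C)CCOCCl
Why: Williamson-type O-alkylation with an α-chloro ether; 1 is symmetric, and after the first etherification the remaining hydroxyl is hydrogen-bonded to the ester carbonyl and reacts more slowly, so one equivalent should stop largely at the mono-ether.

**Step 2**
Reactants: 3 methyl 3-hydroxypropanoate
Product: 4 methyl 3-[(triisopropylsilyl)oxy]propanoate
Conditions: TIPSCl, imidazole, DMF, rt
Reagents that add atoms: chlorotriisopropylsilane, CC(C)[Si](Cl)(C(C)C)C(C)C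
Why: Standard imidazole-promoted silylation of a primary alcohol; the bulky silyl group is chosen because it resists hydroxide, amide bases and β-elimination better than smaller silyl ethers.

**Step 3**
Reactants: 4 methyl 3-[(triisopropylsilyl)oxy]propanoate; 5 methyl formate
Product: 6 methyl 2-formyl-3-[(triisopropylsilyl)oxy]propanoate (racemic, in equilibrium with its hydroxymethylene tautomer)
Conditions: LiN(iPr)2, THF, −78 °C; HCO2Me (3 equiv), −78 → 0 °C; AcOH
Reagents that add atoms: none
Why: Crossed Claisen condensation (formylation) of the lithium ester enolate, which is formed and consumed cold so that β-elimination of the silyloxy group should not compete; the product is held as its stabilised enolate until the quench, so its stereocentre is of no consequence.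

**Step 4**
Reactants: 6 methyl 2-formyl-3-[(triisopropylsilyl)oxy]propanoate
Product: 7 methyl (2E)-3-{[(4-methylphenyl)sulfonyl]oxy}-2-{[(triisopropylsilyl)oxy]methyl}prop-2-enoate
Conditions: TsCl, N-methylimidazole, Et3N, CH2Cl2, 0 °C
Reagents that add atoms: 4-methylbenzenesulfonyl chloride, Cc1ccc(cc1)S(Cl)(=O)=O
Why: O-sulfonylation of the enol of a 1,3-dicarbonyl compound with TsCl activated by N-methylimidazole; with a non-chelating amine base the tosyloxy group is expected trans to the ester (E), though either isomer would serve in step 5.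

**Step 5**
Reactants: 2 methyl 2-hydroxy-4-methyl-6-{[2-(trimethylsilyl)ethoxy]methoxy}benzoate; 7 methyl (2E)-3-{[(4-methylphenyl)sulfonyl]oxy}-2-{[(triisopropylsilyl)oxy]methyl}prop-2-enoate
Product: 8 methyl 2-{[(1E)-3-methoxy-3-oxo-2-{[(triisopropylsilyl)oxy]methyl}prop-1-en-1-yl]oxy}-4-methyl-6-{[2-(trimethylsilyl)ethoxy]methoxy}benzoate
Conditions: Cs2CO3, DABCO (20 mol %), MeCN, rt → 40 °C
Reagents that add atoms: none
Why: Nucleophilic vinylic substitution by addition–elimination: the phenoxide adds to the unhindered β-CH of the acrylate (directly or after DABCO has displaced tosylate to give a β-ammonium acrylate) and the ester-stabilised carbanion expels the leaving group; the ester-trans vinyl ether is expected, and its geometry is irrelevant later.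

**Step 6**
Reactants: 8 methyl 2-{[(1E)-3-methoxy-3-oxo-2-{[(triisopropylsilyl)oxy]methyl}prop-1-en-1-yl]oxy}-4-methyl-6-{[2-(trimethylsilyl)ethoxy]methoxy}benzoate
Product: 9 (2E)-3-[2-(methoxycarbonyl)-5-methyl-3-{[2-(trimethylsilyl)ethoxy]methoxy}phenoxy]-2-{[(triisopropylsilyl)oxy]methyl}prop-2-enoic acid
Conditions: LiOH·H2O, THF/H2O (3:1), 0 °C → rt; then 1 M HCl to pH 4, 0 °C
Reagents that add atoms: lithium hydroxide, [Li+].[OH-]
Why: Saponification by acyl–oxygen cleavage is expected only at the acrylate ester, because the ring A ester is flanked by two ortho oxygen substituents and resists tetrahedral attack; methanol is left out so that no alkoxide can exchange the β-aryloxy group, and both protecting groups are base-stable.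

**Step 7**
Reactants: 9 (2E)-3-[2-(methoxycarbonyl)-5-methyl-3-{[2-(trimethylsilyl)ethoxy]methoxy}phenoxy]-2-{[(triisopropylsilyl)oxy]methyl}prop-2-enoic acid; 10 diazomethane
Product: 12 methyl 2-{[(1E)-4-diazo-3-oxo-2-{[(triisopropylsilyl)oxy]methyl}but-1-en-1-yl]oxy}-4-methyl-6-{[2-(trimethylsilyl)ethoxy]methoxy}benzoate, via acid chloride 11 (not isolated)
Conditions: 1-chloro-N,N,2-trimethylprop-1-en-1-amine, CH2Cl2, 0 °C → rt; then CH2N2 (3 equiv), Et2O, 0 °C → rt
Reagents that add atoms: none
Why: The α-chloroenamine makes acid chloride 11 under neutral conditions, so the acetal-type SEM ether is not exposed to HCl, and C-acylation of diazomethane (first stage of the Arndt–Eistert sequence) gives the diazo ketone while a second equivalent of 10 takes up HCl; the donor-substituted, trisubstituted alkene is a poor dipolarophile, which should suppress pyrazoline formation.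

**Step 8**
Reactants: 13 chloroacetaldehyde dimethyl acetal
Product: 15 methoxyacetylene, via sodium methoxyacetylide 14 (not isolated)
Conditions: NaNH2 (3 equiv), liq. NH3, −33 °C; then sat. aq. NaCl, −70 °C; distilled (bp about 23 °C) into cold ClCH2CH2Cl
Reagents that add atoms: none
Why: Twofold base-induced elimination (methanol, then HCl) from the α-chloro acetal gives acetylide 14, which is protonated on aqueous quench; this is the standard preparation of alkoxyacetylenes.

**Step 9**
Reactants: 12 methyl 2-{[(1E)-4-diazo-3-oxo-2-{[(triisopropylsilyl)oxy]methyl}but-1-en-1-yl]oxy}-4-methyl-6-{[2-(trimethylsilyl)ethoxy]methoxy}benzoate; 15 methoxyacetylene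
Product: 20 methyl 2-[2-hydroxy-4-methoxy-6-{[(triisopropylsilyl)oxy]methyl}phenoxy]-4-methyl-6-{[2-(trimethylsilyl)ethoxy]methoxy}benzoate, via vinylketene 16 (not isolated), via 4-alkenylcyclobutenone 17 (not isolated), via dienylketene 18 (not isolated), via cyclohexa-2,4-dienone 19 (not isolated)
Conditions: 15 (5 equiv), ClCH2CH2Cl (degassed), hν (300 nm), 15 °C, sealed quartz tube; then 80 °C
Reagents that add atoms: none
Why: Photolysis expels dinitrogen from 12 and the alkenyl group migrates to the carbene carbon (Wolff rearrangement, C2'–C3'), giving the 4-aryloxyvinylketene 16 with its alkene geometry intact. The unsubstituted, nucleophilic carbon of 15 attacks the ketene carbonyl carbon and the methoxy-bearing carbon closes on C3', a regiospecific [2+2] cycloaddition (C5'–C6', C3'–C4') that gives cyclobutenone 17. At 80 °C 17 opens by conrotatory four-electron electrocyclic cleavage to dienylketene 18; the opening is reversible, so the isomer with the alkenyl group turned inward, the only one able to cyclise, is drained continuously. Ring B then closes by thermal disrotatory six-electron electrocyclisation of the ketene carbon onto the aryloxy-bearing alkene terminus (C1'–C6'), and dienone 19 tautomerises irreversibly to phenol 20. The closest known reaction type is the Danheiser benzannulation in its photochemical Wolff variant, which joins α,β-unsaturated α'-diazo ketones with alkoxy- or silyloxyalkynes to give resorcinol monoethers; the aryloxy donor at the alkene terminus is a variation within that substrate class. The stereocentres of 17 and 19 are transient and vanish on aromatisation, and the enol ether geometry is of no consequence because either orientation of the terminus leads to 19. The one selectivity required, methoxy meta and not ortho to the new hydroxyl, follows from the polarisation of the ynol ether; capture of 16 by 15 in competition with ketene dimerisation is favoured by the fivefold excess of 15, which, unlike its ethoxy homologue, cannot fragment by retro-ene loss of an alkene on heating.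

**Step 10**
Reactants: 20 methyl 2-[2-hydroxy-4-methoxy-6-{[(triisopropylsilyl)oxy]methyl}phenoxy]-4-methyl-6-{[2-(trimethylsilyl)ethoxy]methoxy}benzoate; 21 prenyl bromide (1-bromo-3-methylbut-2-ene)
Product: 22 methyl 2-[4-methoxy-2-[(3-methylbut-2-en-1-yl)oxy]-6-{[(triisopropylsilyl)oxy]methyl}phenoxy]-4-methyl-6-{[2-(trimethylsilyl)ethoxy]methoxy}benzoate
Conditions: K2CO3, acetone, 50 °C
Reagents that add atoms: none
Why: Williamson ether synthesis on the only free hydroxyl of 20; the soft phenoxide and the primary allylic bromide under mild carbonate conditions should give O-alkylation at the primary carbon without C-alkylation or allylic transposition.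

**Step 11**
Reactants: 22 methyl 2-[4-methoxy-2-[(3-methylbut-2-en-1-yl)oxy]-6-{[(triisopropylsilyl)oxy]methyl}phenoxy]-4-methyl-6-{[2-(trimethylsilyl)ethoxy]methoxy}benzoate
Product: 23 methyl 2-hydroxy-6-[2-(hydroxymethyl)-4-methoxy-6-[(3-methylbut-2-en-1-yl)oxy]phenoxy]-4-methylbenzoate (CNP0532721.0)
Conditions: TBAF (6 equiv), THF/DMPU, 0 → 50 °C; H2O work-up
Reagents that add atoms: none
Why: Fluoride-induced desilylation cleaves the TIPS ether directly and fragments the SEM ether (β-elimination to ethene, then loss of formaldehyde from the hemiacetal); no acid is present, so the aryl prenyl ether and the electron-rich benzyl alcohol are not at risk, and the doubly ortho-substituted ester should resist the basic medium.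

## Compound list

1 | methyl 2,6-dihydroxy-4-methylbenzoate | COC(=O)c1c(O)cc(C)cc1O | starting material
2 | methyl 2-hydroxy-4-methyl-6-{[2-(trimethylsilyl)ethoxy]methoxy}benzoate | COC(=O)c1c(O)cc(C)cc1OCOCC[Si](C)(C)C | intermediate
3 | methyl 3-hydroxypropanoate | COC(=O)CCO | starting material
4 | methyl 3-[(triisopropylsilyl)oxy]propanoate | COC(=O)CCO[Si](C(C)C)(C(C)C)C(C)C | intermediate
5 | methyl formate | COC=O | starting material
6 | methyl 2-formyl-3-[(triisopropylsilyl)oxy]propanoate (racemic, enolisable) | COC(=O)C(C=O)CO[Si](C(C)C)(C(C)C)C(C)C | intermediate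
7 | methyl (2E)-3-{[(4-methylphenyl)sulfonyl]oxy}-2-{[(triisopropylsilyl)oxy]methyl}prop-2-enoate | COC(=O)/C(CO[Si](C(C)C)(C(C)C)C(C)C)=C/OS(=O)(=O)c1ccc(C)cc1 | intermediate
8 | methyl 2-{[(1E)-3-methoxy-3-oxo-2-{[(triisopropylsilyl)oxy]methyl}prop-1-en-1-yl]oxy}-4-methyl-6-{[2-(trimethylsilyl)ethoxy]methoxy}benzoate | COC(=O)c1c(OCOCC[Si](C)(C)C)cc(C)cc1O/C=C(/C(=O)OC)CO[Si](C(C)C)(C(C)C)C(C)C | intermediate
9 | (2E)-3-[2-(methoxycarbonyl)-5-methyl-3-{[2-(trimethylsilyl)ethoxy]methoxy}phenoxy]-2-{[(triisopropylsilyl)oxy]methyl}prop-2-enoic acid | COC(=O)c1c(OCOCC[Si](C)(C)C)cc(C)cc1O/C=C(/C(O)=O)CO[Si](C(C)C)(C(C)C)C(C)C | intermediate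
10 | diazomethane | C=[N+]=[N-] | starting material
11 | (2E)-3-[2-(methoxycarbonyl)-5-methyl-3-{[2-(trimethylsilyl)ethoxy]methoxy}phenoxy]-2-{[(triisopropylsilyl)oxy]methyl}prop-2-enoyl chloride (not isolated) | COC(=O)c1c(OCOCC[Si](C)(C)C)cc(C)cc1O/C=C(/C(Cl)=O)CO[Si](C(C)C)(C(C)C)C(C)C | intermediate
12 | methyl 2-{[(1E)-4-diazo-3-oxo-2-{[(triisopropylsilyl)oxy]methyl}but-1-en-1-yl]oxy}-4-methyl-6-{[2-(trimethylsilyl)ethoxy]methoxy}benzoate | COC(=O)c1c(OCOCC[Si](C)(C)C)cc(C)cc1O/C=C(/C(=O)C=[N+]=[N-])CO[Si](C(C)C)(C(C)C)C(C)C | intermediate
13 | chloroacetaldehyde dimethyl acetal (2-chloro-1,1-dimethoxyethane) | COC(CCl)OC | starting material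
14 | sodium methoxyacetylide (not isolated) | [Na+].[C-]#COC | intermediate
15 | methoxyacetylene (methoxyethyne) | COC#C | intermediate
16 | methyl 2-{[(1Z)-4-oxo-2-{[(triisopropylsilyl)oxy]methyl}buta-1,3-dien-1-yl]oxy}-4-methyl-6-{[2-(trimethylsilyl)ethoxy]methoxy}benzoate (vinylketene, not isolated) | COC(=O)c1c(OCOCC[Si](C)(C)C)cc(C)cc1O/C=C(/C=C=O)CO[Si](C(C)C)(C(C)C)C(C)C | intermediate
17 | methyl 2-{[(1Z)-2-(2-methoxy-4-oxocyclobut-2-en-1-yl)-3-[(triisopropylsilyl)oxy]prop-1-en-1-yl]oxy}-4-methyl-6-{[2-(trimethylsilyl)ethoxy]methoxy}benzoate (racemic, not isolated) | COC1=CC(=O)C1/C(CO[Si](C(C)C)(C(C)C)C(C)C)=C/Oc1cc(C)cc(OCOCC[Si](C)(C)C)c1C(=O)OC | intermediate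
18 | methyl 2-{[(1Z,3E)-4-methoxy-6-oxo-2-{[(triisopropylsilyl)oxy]methyl}hexa-1,3,5-trien-1-yl]oxy}-4-methyl-6-{[2-(trimethylsilyl)ethoxy]methoxy}benzoate (dienylketene, not isolated) | COC(=O)c1c(OCOCC[Si](C)(C)C)cc(C)cc1O/C=C(/C=C(OC)\C=C=O)CO[Si](C(C)C)(C(C)C)C(C)C | intermediate
19 | methyl 2-{[4-methoxy-6-oxo-2-{[(triisopropylsilyl)oxy]methyl}cyclohexa-2,4-dien-1-yl]oxy}-4-methyl-6-{[2-(trimethylsilyl)ethoxy]methoxy}benzoate (racemic, not isolated) | COC(=O)c1c(OCOCC[Si](C)(C)C)cc(C)cc1OC1C(=O)C=C(OC)C=C1CO[Si](C(C)C)(C(C)C)C(C)C | intermediate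
20 | methyl 2-[2-hydroxy-4-methoxy-6-{[(triisopropylsilyl)oxy]methyl}phenoxy]-4-methyl-6-{[2-(trimethylsilyl)ethoxy]methoxy}benzoate | COC(=O)c1c(OCOCC[Si](C)(C)C)cc(C)cc1Oc1c(CO[Si](C(C)C)(C(C)C)C(C)C)cc(OC)cc1O | intermediate
21 | prenyl bromide (1-bromo-3-methylbut-2-ene) | CC(C)=CCBr | starting material
22 | methyl 2-[4-methoxy-2-[(3-methylbut-2-en-1-yl)oxy]-6-{[(triisopropylsilyl)oxy]methyl}phenoxy]-4-methyl-6-{[2-(trimethylsilyl)ethoxy]methoxy}benzoate | COC(=O)c1c(OCOCC[Si](C)(C)C)cc(C)cc1Oc1c(CO[Si](C(C)C)(C(C)C)C(C)C)cc(OC)cc1OCC=C(C)C | intermediate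
23 | methyl 2-hydroxy-6-[2-(hydroxymethyl)-4-methoxy-6-[(3-methylbut-2-en-1-yl)oxy]phenoxy]-4-methylbenzoate | COC(=O)c1c(O)cc(C)cc1Oc1c(CO)cc(OC)cc1OCC=C(C)C | target

## Step count and least certain steps

Total step count: 11. Longest linear sequence: 9 steps (from 3 through steps 2, 3, 4, 5, 6, 7, 9, 10 and 11 to 23).

**Step 9 (key step).** The most likely failure is loss of vinylketene 16 before the volatile, only moderately nucleophilic 15 captures it. The ketene could dimerise or acylate the phenol as it forms, and the aryl enol ether competes for light and could be photodegraded. A smaller risk is the carbene escaping the Wolff shift. The fallback separates ketene generation from the photochemical stage. It sets out from 12, which is irradiated in aqueous THF so that water, present in large excess, traps the ketene at once to give (3Z)-4-[2-(methoxycarbonyl)-5-methyl-3-{[2-(trimethylsilyl)ethoxy]methoxy}phenoxy]-3-{[(triisopropylsilyl)oxy]methyl}but-3-enoic acid F1 (photochemical Arndt–Eistert homologation). The neutral α-chloroenamine converts F1 into the acid chloride of F1, (3Z)-4-aryloxy-3-{[(triisopropylsilyl)oxy]methyl}but-3-enoyl chloride F2. Slow addition of Et3N to F2 in the dark, in the presence of a large excess of 15 in a sealed vessel, regenerates 16 by dehydrochlorination. This is the classical acid chloride/amine/alkoxyacetylene route to 3-alkoxycyclobutenones. The fallback comes back to the route at 16 and runs on through 17 to 20 on heating.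

**Step 5.** The phenoxide of 2 is hindered and conjugated with its ortho ester, so addition at carbon may be slow, and attack at sulfur (sulfonyl transfer, returning 6) may compete. The fallback sets out from 2 and builds the vinyl ether first. Oxa-Michael addition of 2 to methyl propiolate (DABCO cat., CH2Cl2) should give methyl 2-{[(1E)-3-methoxy-3-oxoprop-1-en-1-yl]oxy}-4-methyl-6-{[2-(trimethylsilyl)ethoxy]methoxy}benzoate F3. Iodo-acetoxylation and elimination (N-iodosuccinimide, AcOH; then Et3N) at the nucleophilic α-carbon gives methyl 2-{[(1Z)-2-iodo-3-methoxy-3-oxoprop-1-en-1-yl]oxy}-4-methyl-6-{[2-(trimethylsilyl)ethoxy]methoxy}benzoate F4. Stille coupling with Bu3SnCH2OH (Pd(PPh3)4, dioxane, 90 °C) gives methyl 2-{[(1E)-2-(hydroxymethyl)-3-methoxy-3-oxoprop-1-en-1-yl]oxy}-4-methyl-6-{[2-(trimethylsilyl)ethoxy]methoxy}benzoate F5. Silylation (TIPSCl, imidazole) comes back to the route at 8.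

**Step 6.** Hydroxide may add to the β-carbon and expel the aryloxide (reversal of step 5), or hydrolysis of the donor-deactivated ester may be too slow to stay selective. The fallback sets out from 8 and replaces hydrolysis by a redox detour. iBu2AlH (CH2Cl2, −78 °C) should reduce only the unshielded acrylate ester, giving methyl 2-{[(1Z)-3-hydroxy-2-{[(triisopropylsilyl)oxy]methyl}prop-1-en-1-yl]oxy}-4-methyl-6-{[2-(trimethylsilyl)ethoxy]methoxy}benzoate F6. MnO2 oxidises the allylic alcohol to methyl 2-{[(1E)-3-oxo-2-{[(triisopropylsilyl)oxy]methyl}prop-1-en-1-yl]oxy}-4-methyl-6-{[2-(trimethylsilyl)ethoxy]methoxy}benzoate F7. Pinnick oxidation (NaClO2, NaH2PO4, 2-methylbut-2-ene, tBuOH/H2O) comes back to the route at 9.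

**Step 7.** Diazomethane may add as a 1,3-dipole across the acryloyl double bond, or acylation of the deactivated acid chloride may be so slow that chloride attacks the diazonium intermediate to give a chloromethyl ketone. Traces of HCl could also cleave the SEM ether. The fallback sets out from 9 and avoids both acid chloride and diazomethane. Amide coupling (MeNHOMe·HCl, EDC·HCl, iPr2NEt) gives Weinreb amide methyl 2-{[(1E)-3-[methoxy(methyl)amino]-3-oxo-2-{[(triisopropylsilyl)oxy]methyl}prop-1-en-1-yl]oxy}-4-methyl-6-{[2-(trimethylsilyl)ethoxy]methoxy}benzoate F8. MeMgBr (THF, −78 → 0 °C) gives methyl ketone methyl 2-{[(1E)-3-oxo-2-{[(triisopropylsilyl)oxy]methyl}but-1-en-1-yl]oxy}-4-methyl-6-{[2-(trimethylsilyl)ethoxy]methoxy}benzoate F9. Its kinetic enolate (LiN(SiMe3)2, −78 °C) is trifluoroacetylated with CF3CO2CH2CF3 to methyl 2-{[(1E)-6,6,6-trifluoro-3,5-dioxo-2-{[(triisopropylsilyl)oxy]methyl}hex-1-en-1-yl]oxy}-4-methyl-6-{[2-(trimethylsilyl)ethoxy]methoxy}benzoate F10. Detrifluoroacetylative diazo transfer (MsN3, Et3N, H2O, MeCN) comes back to the route at 12.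

**Step 11.** Fragmentation of the aryl SEM ether by fluoride may be incomplete at temperatures the molecule tolerates, and the formaldehyde released may hydroxymethylate the liberated ring A phenoxide. The fallback sets out from 20 and changes the order of events. Both protecting groups are removed with aqueous HCl in THF (40 °C) before any prenyl ether exists, giving methyl 2-hydroxy-6-[2-hydroxy-6-(hydroxymethyl)-4-methoxyphenoxy]-4-methylbenzoate F11. Prenylation of F11 with 21 (1.05 equiv) and K2CO3 in acetone should then alkylate only the ring B phenol, because the ring A phenol is hydrogen-bonded to its ester and the primary alcohol is not deprotonated. This comes back to the route at 23.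

## Further compounds

F1 | step 9 | (3Z)-4-[2-(methoxycarbonyl)-5-methyl-3-{[2-(trimethylsilyl)ethoxy]methoxy}phenoxy]-3-{[(triisopropylsilyl)oxy]methyl}but-3-enoic acid | COC(=O)c1c(OCOCC[Si](C)(C)C)cc(C)cc1O/C=C(/CC(O)=O)CO[Si](C(C)C)(C(C)C)C(C)C
F2 | step 9 | (3Z)-4-[2-(methoxycarbonyl)-5-methyl-3-{[2-(trimethylsilyl)ethoxy]methoxy}phenoxy]-3-{[(triisopropylsilyl)oxy]methyl}but-3-enoyl chloride | COC(=O)c1c(OCOCC[Si](C)(C)C)cc(C)cc1O/C=C(/CC(Cl)=O)CO[Si](C(C)C)(C(C)C)C(C)C
F3 | step 5 | methyl 2-{[(1E)-3-methoxy-3-oxoprop-1-en-1-yl]oxy}-4-methyl-6-{[2-(trimethylsilyl)ethoxy]methoxy}benzoate | COC(=O)/C=C/Oc1cc(C)cc(OCOCC[Si](C)(C)C)c1C(=O)OC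
F4 | step 5 | methyl 2-{[(1Z)-2-iodo-3-methoxy-3-oxoprop-1-en-1-yl]oxy}-4-methyl-6-{[2-(trimethylsilyl)ethoxy]methoxy}benzoate | COC(=O)/C(I)=C/Oc1cc(C)cc(OCOCC[Si](C)(C)C)c1C(=O)OC
F5 | step 5 | methyl 2-{[(1E)-2-(hydroxymethyl)-3-methoxy-3-oxoprop-1-en-1-yl]oxy}-4-methyl-6-{[2-(trimethylsilyl)ethoxy]methoxy}benzoate | COC(=O)/C(CO)=C/Oc1cc(C)cc(OCOCC[Si](C)(C)C)c1C(=O)OC
F6 | step 6 | methyl 2-{[(1Z)-3-hydroxy-2-{[(triisopropylsilyl)oxy]methyl}prop-1-en-1-yl]oxy}-4-methyl-6-{[2-(trimethylsilyl)ethoxy]methoxy}benzoate | COC(=O)c1c(OCOCC[Si](C)(C)C)cc(C)cc1O/C=C(/CO)CO[Si](C(C)C)(C(C)C)C(C)C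
F7 | step 6 | methyl 2-{[(1E)-3-oxo-2-{[(triisopropylsilyl)oxy]methyl}prop-1-en-1-yl]oxy}-4-methyl-6-{[2-(trimethylsilyl)ethoxy]methoxy}benzoate | COC(=O)c1c(OCOCC[Si](C)(C)C)cc(C)cc1O/C=C(/C=O)CO[Si](C(C)C)(C(C)C)C(C)C
F8 | step 7 | methyl 2-{[(1E)-3-[methoxy(methyl)amino]-3-oxo-2-{[(triisopropylsilyl)oxy]methyl}prop-1-en-1-yl]oxy}-4-methyl-6-{[2-(trimethylsilyl)ethoxy]methoxy}benzoate | COC(=O)c1c(OCOCC[Si](C)(C)C)cc(C)cc1O/C=C(/C(=O)N(C)OC)CO[Si](C(C)C)(C(C)C)C(C)C
F9 | step 7 | methyl 2-{[(1E)-3-oxo-2-{[(triisopropylsilyl)oxy]methyl}but-1-en-1-yl]oxy}-4-methyl-6-{[2-(trimethylsilyl)ethoxy]methoxy}benzoate | COC(=O)c1c(OCOCC[Si](C)(C)C)cc(C)cc1O/C=C(/C(C)=O)CO[Si](C(C)C)(C(C)C)C(C)C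
F10 | step 7 | methyl 2-{[(1E)-6,6,6-trifluoro-3,5-dioxo-2-{[(triisopropylsilyl)oxy]methyl}hex-1-en-1-yl]oxy}-4-methyl-6-{[2-(trimethylsilyl)ethoxy]methoxy}benzoate | COC(=O)c1c(OCOCC[Si](C)(C)C)cc(C)cc1O/C=C(/C(=O)CC(=O)C(F)(F)F)CO[Si](C(C)C)(C(C)C)C(C)C
F11 | step 11 | methyl 2-hydroxy-6-[2-hydroxy-6-(hydroxymethyl)-4-methoxyphenoxy]-4-methylbenzoate | COC(=O)c1c(O)cc(C)cc1Oc1c(CO)cc(OC)cc1O
A1 | alternative 1 | methyl 2-[2-{[tert-butyl(dimethyl)silyl]oxymethyl}-4-methoxy-6-[(3-methylbut-2-en-1-yl)oxy]phenoxy]-6-(methoxymethoxy)-4-methylbenzoate | COCOc1cc(C)cc(Oc2c(CO[Si](C)(C)C(C)(C)C)cc(OC)cc2OCC=C(C)C)c1C(=O)OC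
A2 | alternative 1 | 3-(methoxymethoxy)-5-methyl-2-(trimethylsilyl)phenyl trifluoromethanesulfonate | COCOc1cc(C)cc(OS(=O)(=O)C(F)(F)F)c1[Si](C)(C)C
A3 | alternative 1 | 2-{[tert-butyl(dimethyl)silyl]oxymethyl}-4-methoxy-6-[(3-methylbut-2-en-1-yl)oxy]phenol | Oc1c(CO[Si](C)(C)C(C)(C)C)cc(OC)cc1OCC=C(C)C
A4 | alternative 2 | 2-hydroxy-4-methyl-6-{[2,4-dioxo-6-{[(triisopropylsilyl)oxy]methyl}cyclohexyl]oxy}benzoic acid (mixture of diastereomers) | Cc1cc(O)c(C(O)=O)c(OC2C(CO[Si](C(C)C)(C(C)C)C(C)C)CC(=O)CC2=O)c1
A5 | alternative 2 | 2-hydroxy-4-methyl-6-(2-oxopropoxy)benzoic acid | Cc1cc(O)c(C(O)=O)c(OCC(C)=O)c1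
A6 | alternative 2 | methyl (2E)-4-[(triisopropylsilyl)oxy]but-2-enoate | COC(=O)/C=C/CO[Si](C(C)C)(C(C)C)C(C)C
A7 | alternative 3 | methyl 2-[2-{[tert-butyl(dimethyl)silyl]oxymethyl}-4-methoxy-6-[(3-methylbut-2-en-1-yl)oxy]phenoxy]-6-hydroxy-4-methylbenzoate | COC(=O)c1c(O)cc(C)cc1Oc1c(CO[Si](C)(C)C(C)(C)C)cc(OC)cc1OCC=C(C)C
A8 | alternative 3 | 1-methoxy-3-methyl-1-(trimethylsilyloxy)buta-1,3-diene (mixture of ketene acetal geometries) | COC(O[Si](C)(C)C)=CC(C)=C
A9 | alternative 3 | methyl 3-[2-{[tert-butyl(dimethyl)silyl]oxymethyl}-4-methoxy-6-[(3-methylbut-2-en-1-yl)oxy]phenoxy]prop-2-ynoate | COC(=O)C#COc1c(CO[Si](C)(C)C(C)(C)C)cc(OC)cc1OCC=C(C)C
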